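## The problem

The target is a briarane. A ten-membered carbocycle (C1–C10) is trans-fused at C1/C10 to a cyclohexenone (ring A, C1, C10–C14), and a γ-lactone (O–C7, C8, C17, C19) is fused across C7–C8. Ten stereocentres must be set (C1, C2, C3, C6–C11, C17), three of them fully substituted (C1, C8, C11), and eight lie on the medium ring. Some centres can direct others: C8 can direct the aldehyde faces at C7 and C9, C1 can direct C10, C10 can direct C11, and only the ring conformation can direct the 2,3-epoxide. Several groups rule out rough conditions. The secondary allylic chloride at C6 sits next to an oxygen-bearing carbon, so base gives epoxide or elimination and nucleophiles attack with allylic shift. The C8 carbinol is β to the lactone carbonyl, the trans-epoxide is acid-labile, and the acetoxyacetate and the enone are base- and nucleophile-sensitive. The key step rests on one feature: C16=C5–C6(Cl)–C7(O) is the syn chlorohydrin of a 2-substituted allyl unit, and the C7 oxygen is γ to the C19 carbonyl. One allyl transfer to a C7 aldehyde can therefore set the chloride, the carbinol and the exocyclic methylene, and the new alkoxide can close the lactone. The second large problem is closing the ten-membered ring without disturbing this domain.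

## Retrosynthesis

Positions carry briarane numbers (C1–C20); compounds carry the numbers of the steps below.

**Epoxide last (42 ⇒ 41).** The two C–O bonds of the epoxide are cut first. The epoxide is the group least likely to survive acid, fluoride or Lewis acids, so it is made in the final step from the E-alkene of 41 with a neutral oxygen-transfer reagent. The alkene must be the most nucleophilic of three, which holds: C5=C16 is hindered and deactivated by the allylic chloride, and C13=C14 is part of an enone.

**Acyl group and protecting groups (41 ⇒ 40 ⇒ 39).** The C9 ester C–O bond is cut next, because an acetoxyacetate would not survive the strong base of the ring closure. In 39 the C8 and C9 oxygens are both methoxymethyl ethers, removed together; the secondary C9 hydroxyl of 40 is then acylated in preference to the tertiary C8 hydroxyl.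

**Ring closure at C2=C3 (39 ⇒ 38).** The ten-membered ring is opened at the C2=C3 double bond, which a Julia–Kocienski reaction can form with E geometry. The alternative cut at C9–C10 would close the ring at a bond between two stereocentres. The sulfone is placed on C3 and the aldehyde on C2: a C2 aldehyde on quaternary C1 cannot enolise, whereas a C3 aldehyde would be β,γ-unsaturated to C5=C16 and would isomerise under base. Precursor 38 is acyclic between the lactone domain and ring A.

**Ring A functionality (38 ⇒ 34 ⇒ 33 ⇒ 32 ⇒ 31 ⇒ 30).** The C11–O bond and the hydrogen on C20 are cut. A methyl nucleophile adding to a C11 ketone would enter anti to the C9 substituent on C10 and anti to the C15 methyl, giving the wrong epimer. The order is therefore reversed: C20 is attached first as a methylene (31), the C12 ketal is opened to the cross-conjugated dienone 32, and oxygen is then delivered to C11 from the open α face (33). Ketone 30 is much simpler, carrying only a C11 carbonyl and a masked C12 ketone.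

**Union at C9–C10 (30 ⇒ 29 ⇒ 28 + 27).** The C9–C10 bond is cut as an aldol between aldehyde 28 and silyl enol ether 27, whose enol can only lie towards C10 because C12 is a ketal. A non-chelated addition to 28 is expected to give the C9 epimer, so the C8 oxygen carries a chelating methoxymethyl group and the reaction is run with a chelating magnesium Lewis acid. The same step sets C10 anti to the bulky silyloxymethyl group on C1.

**Key cut at C6–C7 and the lactone C–O bond (28 ⇒ 17 ⇒ 9 + 13 through 14).** Lactone 17 is cut at C6–C7 and at O–C19. The forward reaction is the addition of γ-chloroallylborane 14, made in the flask from allylic chloride 13, to aldehyde 9, followed by lactonisation. This installs the chloride directly, with no later substitution at a centre prone to allylic shift. The reaction must deliver syn C6/C7, the correct aldehyde face, and lactone closure in preference to epoxide closure.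

**Aldehyde 9 (9 ⇒ 8 ⇒ 7 ⇒ 6 ⇒ 3 + 5).** The C8–C17 bond is cut as a catalytic, anti-selective aldol between ketoester 3 (from 1) and thioester silyl ketene acetal 5 (from 4). An aldol on a symmetric dihydroxyacetone derivative would leave C8 unset; here the two arms on C8 differ in oxidation level from the start (C7 ester, C9 silyl ether), and C8 and C17 are set together.

**Ring A fragment (27 ⇒ 26 ⇒ 23 ⇒ 22 ⇒ 20 ⇒ 18 + 19).** The C1 quaternary centre comes from an enantioselective Diels–Alder reaction of aminosiloxydiene 18 with methacrolein 19. Elimination of the amine gives enone 22 regiospecifically, so C12=O and C13=C14 are in place from the start. C11 is then oxidised and C12 masked.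

**Allylic chloride 13 (13 ⇒ 12 ⇒ 11 ⇒ 10).** Dimethyl itaconate 10 already holds C3–C6 and C16. Reduction, selective allylic chlorination and silylation give 13 without the regiochemical ambiguity of chlorinating an isoprenol derivative.

## Roads not taken

Alternative 1: The cut is through a C3–C8 bond of a fused tricyclic skeleton. A potassium alkoxide-induced fragmentation of a C8 tertiary alkoxide with loss of a C2 sulfonate would open the ten-membered ring and give cyclodecadienone A1. Its merits are real: the medium ring is formed from strain-free six-membered rings, and the E geometry of C2=C3 follows from the antiperiplanar arrangement. In ring formation it is better than the chosen plan, which must close a ten-membered ring against entropy. Its weak point is what A1 lacks: the C5 methylene, the C6 chloride, the C7 oxygen, the C8 carbinol, C17 and the lactone. All of these would have to be added to a flexible medium-ring enone, where facial control is poor and the chloride would have to be introduced late beside an enolisable ketone. The chosen plan sets C6, C7, C8 and C17 in open-chain compounds by reagent and alkene geometry and accepts the harder ring closure.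

Alternative 2: The cut is the C11–C12 bond of ring A. A carbene-catalysed crossed benzoin reaction between a C12 aldehyde and a C11 methyl ketone would close ring A last and give α-ketol A2. It is better than the chosen plan at C11: the tertiary α-ketol is formed in one catalytic step, where the chosen route needs methylenation, ketal hydrolysis and oxygenation. Its weak points are three. A2 carries a silyl ether at C6 with the opposite configuration, so the chloride must be introduced later by substitution with inversion at a hindered allylic position, where allylic shift competes. Ring A of A2 is saturated at C13–C14 and must be dehydrogenated late. And C11 is set by the conformation of a ten-membered ring that already holds the epoxide. The chosen plan installs the chloride directly and has C13=C14 and the C1 centre in place before the fragments are joined.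

Alternative 3: The cut is the lactone C7–O bond and the C6–Cl bond on a six-membered quinol. A carbonate-mediated oxa-Michael addition of a quinol carboxylate, with chlorination of the resulting enolate, would give cis-fused chloro lactone A3 in one step. It is clearly shorter to the chloro lactone than the chosen plan, and the cis ring fusion relates C7 and C8 reliably. Its weak points lie after the key step. In A3 the carbon that becomes C5 is a ring ketone flanked by the chloride, so C6 can epimerise or eliminate. The cyclohexenone must be cleaved oxidatively to release the chain ends, and the ketone must be methylenated without base. The chloride enters on the convex face of the enolate, which need not be the face required for the syn C6/C7 relation. The chosen plan obtains C5=C16 by allylic transposition, and both chain ends (C3 and C9) emerge as differentiated silyl ethers.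

Key step: step 11

Assumption: the ligand antipode written in step 11 is taken to give the configurations drawn; if its sense of induction is the opposite, the mirror-image ligand is used and nothing else changes. In steps 4 and 12, one calibration run each settles the choice of catalyst enantiomer.

## Route

Step 1
Reactants: 1 methyl pyruvate
Product: 2 methyl 2-[(triethylsilyl)oxy]prop-2-enoate
Conditions: TESOTf, Et3N, CH2Cl2, 0 °C
Reagents that add atoms: triethylsilyl trifluoromethanesulfonate, CC[Si](CC)(CC)OS(=O)(=O)C(F)(F)F
Why: Soft enolisation of the ketone and O-silylation (silyl enol ether formation); the ester cannot enolise, so only one enol ether can form.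

Step 2
Reactants: 2 methyl 2-[(triethylsilyl)oxy]prop-2-enoate
Product: 3 methyl 2-oxo-3-[(triethylsilyl)oxy]propanoate
Conditions: dimethyldioxirane, acetone, −20 → 23 °C
Reagents that add atoms: dimethyldioxirane, CC1(C)OO1
Why: Rubottom oxidation: epoxidation of the silyl enol ether and 1,4-silyl shift should give the α-silyloxy ketone directly under neutral conditions, which keeps the primary silyl ether.

Step 3
Reactants: 4 S-ethyl propanethioate
Product: 5 (Z)-1-(ethylsulfanyl)-1-[(trimethylsilyl)oxy]prop-1-ene
Conditions: LiN(i-Pr)2, THF, −78 °C; Me3SiCl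
Reagents that add atoms: chlorotrimethylsilane, C[Si](C)(C)Cl
Why: Kinetic enolisation of the thioester and O-silylation (silyl ketene acetal formation); lithium amide in THF without a polar cosolvent should give the Z isomer.

Step 4
Reactants: 3 methyl 2-oxo-3-[(triethylsilyl)oxy]propanoate; 5 (Z)-1-(ethylsulfanyl)-1-[(trimethylsilyl)oxy]prop-1-ene
Product: 6 methyl (2R,3R)-4-(ethylsulfanyl)-2-hydroxy-3-methyl-4-oxo-2-{[(triethylsilyl)oxy]methyl}butanoate
Conditions: Sn(OTf)2 (10 mol %), 2,6-bis(4-benzyl-4,5-dihydrooxazol-2-yl)pyridine (12 mol %, whichever enantiomer gives (2R,3R)-6), CH2Cl2, −78 °C; then citric acid, MeOH, 0 °C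
Reagents that add atoms: none
Why: Catalytic enantioselective anti-selective Mukaiyama aldol addition to an α-keto ester: the divalent tin–bis(oxazoline)pyridine complex binds the two carbonyls of 3, the ligand shields one ketone face and the open transition state should give the anti relation between the C8 hydroxyl and the C17 methyl; the mild acidic methanol removes only the tertiary trimethylsilyl ether.

Step 5
Reactants: 6 thioester aldol adduct
Product: 7 dimethyl (2R,3R)-2-hydroxy-3-methyl-2-{[(triethylsilyl)oxy]methyl}butanedioate
Conditions: AgOCOCF3, 2,6-lutidine, MeOH, 23 °C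
Reagents that add atoms: methanol, CO
Why: Thiophile-promoted transesterification of a thioester; silver activates sulfur selectively, so no base that could trigger retro-aldol is needed and the buffer keeps the triethylsilyl ether.

Step 6
Reactants: 7 hydroxy diester
Product: 8 dimethyl (2R,3R)-2-(methoxymethoxy)-3-methyl-2-{[(triethylsilyl)oxy]methyl}butanedioate
Conditions: MOMCl, i-Pr2NEt, NaI (cat.), ClCH2CH2Cl, 50 °C
Reagents that add atoms: chloromethyl methyl ether, COCCl
Why: Alkylation of a tertiary α-hydroxy ester with an activated halide (acetal protection); the methoxymethyl group is chosen because it can chelate in steps 7 and 20.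

Step 7
Reactants: 8 methoxymethyl ether diester
Product: 9 methyl (2R,3R)-3-formyl-3-(methoxymethoxy)-2-methyl-4-[(triethylsilyl)oxy]butanoate
Conditions: i-Bu2AlH (1.1 equiv), CH2Cl2, −78 °C; aq. KNaC4H4O6
Reagents that add atoms: none
Why: Partial reduction of an ester to an aldehyde; the α-alkoxy ester should be reduced selectively because aluminium is chelated between its carbonyl and the methoxymethyl oxygen and the tetrahedral intermediate survives until work-up; no free γ-hydroxy ester is formed, so premature lactonisation is avoided.

Step 8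
Reactants: 10 dimethyl itaconate
Product: 11 2-methylidenebutane-1,4-diol
Conditions: i-Bu2AlH (4.5 equiv), CH2Cl2, −78 → 0 °C
Reagents that add atoms: none
Why: 1,2-Reduction of both esters; the aluminium hydride reduces the conjugated ester at the carbonyl and leaves the 1,1-disubstituted alkene.

Step 9
Reactants: 11 2-methylidenebutane-1,4-diol
Product: 12 3-(chloromethyl)but-3-en-1-ol
Conditions: N-chlorosuccinimide, Me2S, CH2Cl2, −20 → 0 °C
Reagents that add atoms: N-chlorosuccinimide, O=C1CCC(=O)N1Cl
Why: Corey–Kim chlorination: under these neutral conditions only the allylic alkoxysulfonium ion is displaced by chloride, so the homoallylic hydroxyl is kept.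

Step 10
Reactants: 12 3-(chloromethyl)but-3-en-1-ol
Product: 13 tert-butyl{[3-(chloromethyl)but-3-en-1-yl]oxy}diphenylsilane
Conditions: TBDPSCl, imidazole, CH2Cl2, 0 °C
Reagents that add atoms: tert-butyl(chloro)diphenylsilane, CC(C)(C)[Si](Cl)(c1ccccc1)c1ccccc1
Why: Silylation of a primary alcohol; the robust silyl ether survives all acidic and Lewis acidic steps up to step 26.

Step 11
Reactants: 13 tert-butyl{[3-(chloromethyl)but-3-en-1-yl]oxy}diphenylsilane; 9 aldehyde
Product: 17 chloro lactone, via chloroallylborane 14 (not isolated), via borinate 15 (not isolated), via hydroxy ester 16 (not isolated)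
Conditions: 13, (+)-Ipc2BOMe, LiN(c-C6H11)2, Et2O, −95 °C; BF3·OEt2, −95 °C; then 9, −95 → −78 °C; HOCH2CH2NH2, 23 °C; PPTS (cat.), PhMe, 50 °C
Reagents that add atoms: none
Why: The lithium amide removes a proton from the CH2Cl group of 13 in the presence of the borinate, the chloroallyl anion is trapped on boron, BF3·OEt2 strips methoxide and 1,3-boron shifts settle on borane 14 with chlorine cis to the CH2B carbon (formally E by the sequence rule, Z in the usual sense of γ-substituted allylboron reagents). Borane 14 binds the aldehyde oxygen of 9 and transfers the allyl unit through a closed six-membered chair with the aldehyde substituent equatorial and chlorine axial, which forms C6–C7, moves the double bond to C5=C16 and gives the syn chlorohydrin as borinate 15. The closest known reaction type is the (Z)-γ-chloroallylboration of aldehydes with dialkylboranes made from allyl chloride in the same way; the extension is the 2-substituent of the allyl unit and the α-quaternary aldehyde. C6 is fixed by the reagent geometry; C7 is fixed by the aldehyde face, where the isopinocampheyl groups derived from (−)-α-pinene direct attack to the Re face, the same face favoured by the Felkin–Anh/Cornforth arrangement of 9 (methoxymethoxy group anti, attack past CH2OSiEt3 and not past CH(CH3)CO2CH3), so reagent and substrate are matched. Ethanolamine removes boron and frees hydroxy ester 16, whose C7 hydroxyl closes the γ-lactone by 5-exo-trig acyl substitution on the C19 methyl ester under mild acid, helped by the quaternary C8. The step needs regioselective deprotonation (secured by the acidity of the allylic CH2Cl group and the in situ trap), reaction at the aldehyde and not the ester (allylboranes add to aldehydes at −95 °C), and lactone closure in preference to epoxide closure (secured by the absence of base).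

Step 12
Reactants: 18 (E)-1-(dimethylamino)-3-[(tert-butyldimethylsilyl)oxy]buta-1,3-diene; 19 methacrolein
Product: 20 (1R,2S)-2-(dimethylamino)-1-methyl-4-[(tert-butyldimethylsilyl)oxy]cyclohex-3-ene-1-carbaldehyde
Conditions: the appropriate enantiomer of trans-2,2-dimethyl-α,α,α′,α′-tetra(1-naphthyl)-1,3-dioxolane-4,5-dimethanol (20 mol %), PhMe, −80 °C
Reagents that add atoms: none
Why: Hydrogen-bond-catalysed enantioselective Diels–Alder reaction: the diol activates the aldehyde and shields one face, the amino terminus of the diene bonds to the α-carbon of methacrolein, and the quaternary C1 is set; the C14 amine centre is lost in step 13.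

Step 13
Reactants: 20 Diels–Alder adduct
Product: 22 (R)-4-(hydroxymethyl)-4-methylcyclohex-2-en-1-one, via amino alcohol 21 (not isolated)
Conditions: LiAlH4, Et2O, −78 → 0 °C; then HF (aq.), MeCN, 23 °C
Reagents that add atoms: none
Why: Hydride reduction of the aldehyde, then hydrolysis of the silyl enol ether and β-elimination of dimethylamine; the elimination places the double bond at C13=C14 only, so the C1 centre stays defined.

Step 14
Reactants: 22 (R)-4-(hydroxymethyl)-4-methylcyclohex-2-en-1-one
Product: 23 (R)-4-{[(tert-butyldiphenylsilyl)oxy]methyl}-4-methylcyclohex-2-en-1-one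
Conditions: TBDPSCl, imidazole, DMF, 23 °C
Reagents that add atoms: tert-butyl(chloro)diphenylsilane, CC(C)(C)[Si](Cl)(c1ccccc1)c1ccccc1
Why: Silylation of a neopentyl primary alcohol; the large silyloxymethyl group later directs the electrophile at C10 to the face of the C15 methyl.

Step 15
Reactants: 23 silyl ether enone
Product: 24 (4R)-4-{[(tert-butyldiphenylsilyl)oxy]methyl}-6-hydroxy-4-methylcyclohex-2-en-1-one
Conditions: LiN(i-Pr)2, THF, −78 °C; 2-(phenylsulfonyl)-3-phenyloxaziridine
Reagents that add atoms: 2-(phenylsulfonyl)-3-phenyloxaziridine, O=S(=O)(c1ccccc1)N1OC1c1ccccc1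
Why: Kinetic α′-enolisation of the enone and enolate oxidation with an N-sulfonyloxaziridine; the configuration of the new carbinol (C11) is irrelevant because it is oxidised in step 17.

Step 16
Reactants: 24 α′-hydroxy enone
Product: 25 (8R)-8-{[(tert-butyldiphenylsilyl)oxy]methyl}-8-methyl-1,4-dioxaspiro[4.5]dec-9-en-6-ol
Conditions: Me3SiOCH2CH2OSiMe3, TMSOTf (cat.), CH2Cl2, −78 → −20 °C; then K2CO3, MeOH, 0 °C
Reagents that add atoms: 1,2-bis(trimethylsilyloxy)ethane, C[Si](C)(C)OCCO[Si](C)(C)C
Why: Ketalisation with a bis-silyl glycol under aprotic conditions; the double bond cannot move out of conjugation because C1 is quaternary, and the basic methanol only removes the silyl ether formed on the hydroxyl.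

Step 17
Reactants: 25 hydroxy ketal
Product: 26 (8R)-8-{[(tert-butyldiphenylsilyl)oxy]methyl}-8-methyl-1,4-dioxaspiro[4.5]dec-9-en-6-one
Conditions: Dess–Martin periodinane, NaHCO3, CH2Cl2, 23 °C
Reagents that add atoms: none
Why: Oxidation of a secondary alcohol with a hypervalent iodine reagent; the buffer protects the allylic ketal.

Step 18
Reactants: 26 keto ketal
Product: 27 {[(8S)-8-{[(tert-butyldiphenylsilyl)oxy]methyl}-8-methyl-1,4-dioxaspiro[4.5]deca-6,9-dien-6-yl]oxy}trimethylsilane
Conditions: TMSOTf, Et3N, CH2Cl2, 0 °C
Reagents that add atoms: trimethylsilyl trifluoromethanesulfonate, C[Si](C)(C)OS(=O)(=O)C(F)(F)F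
Why: Silyl enol ether formation by soft enolisation; the ketone has α-hydrogens only on C10, so the enol ether is regiodefined.

Step 19
Reactants: 17 chloro lactone
Product: 28 C9 aldehyde lactone
Conditions: (COCl)2, DMSO, CH2Cl2, −78 → −40 °C; Et3N, −78 → 0 °C
Reagents that add atoms: none
Why: Direct Swern oxidation of a primary triethylsilyl ether: the chlorosulfonium ion attacks the least hindered silyl ether oxygen, so the aldehyde forms without a free C9 alcohol that could translactonise; the primary tert-butyldiphenylsilyl ether and the acetal are inert.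

Step 20
Reactants: 28 C9 aldehyde lactone; 27 silyl enol ether
Product: 29 C9–C10 aldol adduct
Conditions: MgBr2·OEt2 (3 equiv), CH2Cl2, −78 → −30 °C
Reagents that add atoms: none
Why: Chelation-controlled Mukaiyama aldol addition: magnesium bridges the aldehyde oxygen and the C8 methoxymethyl oxygen, and the enol ether attacks the face of the chelate flanked by C17 (which shows only hydrogen on that side) and not by C7 with its chloroallyl group, which should set C9. C10 is set by attack anti to the silyloxymethyl group on C1, and the open transition state gives the syn relation between the C9 oxygen and C1 that these two preferences require.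

Step 21
Reactants: 29 aldol adduct
Product: 30 bis(methoxymethyl) ether ketone
Conditions: MOMCl, i-Pr2NEt, Bu4NI (cat.), CH2Cl2, 40 °C
Reagents that add atoms: chloromethyl methyl ether, COCCl
Why: Acetal protection of the secondary hydroxyl under weakly basic conditions that should not open the β-hydroxy ketone; both methoxymethyl groups can later be removed in one step.

Step 22
Reactants: 30 bis(methoxymethyl) ether ketone
Product: 31 C11 methylidene ketal
Conditions: Cp2Ti(μ-Cl)(μ-CH2)AlMe2, pyridine, THF–PhMe, −40 → 0 °C
Reagents that add atoms: titanium–aluminium methylidene reagent, C[Al-]1(C)C[Ti](C2C=CC=C2)(C2C=CC=C2)[Cl+]1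
Why: Carbonyl methylenation with a titanium methylidene; the reagent is not basic, so C10 is not epimerised and no β-elimination occurs, and ketones react faster than the lactone.

Step 23
Reactants: 31 C11 methylidene ketal
Product: 32 cross-conjugated dienone
Conditions: PPTS (cat.), acetone–H2O, 23 °C
Reagents that add atoms: water, O
Why: Acid-catalysed ketal hydrolysis; the ketal is doubly allylic and should open under conditions that leave the methoxymethyl and silyl ethers in place.

Step 24
Reactants: 32 cross-conjugated dienone
Product: 33 C11 tertiary α-ketol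
Conditions: Mn(dpm)3 (cat., dpm = dipivaloylmethanate), PhSiH3, O2 (1 atm), i-PrOH–CH2Cl2, 0 °C; then P(OEt)3
Reagents that add atoms: dioxygen, O=O
Why: Hydrogen-atom-transfer reductive oxygenation of an enone: the trivalent manganese hydride delivers hydrogen to the terminal carbon of the activated exocyclic methylene, making C20 a methyl group, and the α-keto radical at C11 is trapped by oxygen on the α face, anti to the C9 substituent on C10 and to the C15 methyl; the phosphite reduces the hydroperoxide.

Step 25
Reactants: 33 C11 tertiary α-ketol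
Product: 34 C11 acetate
Conditions: Ac2O, DMAP, Et3N, CH2Cl2, 40 °C
Reagents that add atoms: acetic anhydride, CC(=O)OC(C)=O
Why: Nucleophile-catalysed acylation; the α-ketol hydroxyl is the only free hydroxyl in 33.

Step 26
Reactants: 34 C11 acetate
Product: 35 C2,C3 diol
Conditions: Bu4NF, AcOH, THF, 0 → 23 °C
Reagents that add atoms: none
Why: Fluoride cleavage of both primary silyl ethers; acetic acid buffers the fluoride so that the acetate and the lactone are kept.

Step 27
Reactants: 35 C2,C3 diol
Product: 36 C3 phenyltetrazolyl sulfide
Conditions: 1-phenyl-1H-tetrazole-5-thiol, PPh3, DIAD, THF, 0 °C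
Reagents that add atoms: 1-phenyl-1H-tetrazole-5-thiol, Sc1nnnn1-c1ccccc1
Why: Mitsunobu thioetherification; the unhindered C3 hydroxyl reacts, while the neopentyl C2 hydroxyl on quaternary C1 is too hindered for displacement.

Step 28
Reactants: 36 C3 sulfide
Product: 37 C3 sulfone
Conditions: (NH4)6Mo7O24·4H2O (cat.), H2O2 (30 % aq.), EtOH, 0 → 23 °C
Reagents that add atoms: hydrogen peroxide, OO
Why: Molybdate-catalysed oxidation of a sulfide to a sulfone; the peroxomolybdate is electrophilic and should spare the enone and the hindered 1,1-disubstituted alkene.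

Step 29
Reactants: 37 C3 sulfone
Product: 38 C2 aldehyde sulfone
Conditions: Dess–Martin periodinane, NaHCO3, CH2Cl2, 23 °C
Reagents that add atoms: none
Why: Oxidation of the neopentyl primary alcohol to an aldehyde that cannot enolise.

Step 30
Reactants: 38 C2 aldehyde sulfone
Product: 39 ten-membered E-alkene
Conditions: KN(SiMe3)2, THF, −78 → 23 °C, 1 mM, slow addition of base
Reagents that add atoms: none
Why: Intramolecular Julia–Kocienski olefination: the sulfonyl carbanion at C3 adds to the C2 aldehyde, and Smiles rearrangement with loss of sulfur dioxide and the tetrazolone forms C2=C3; the E alkene is the expected outcome of the anti addition–elimination sequence and the geometry the trans-fused ring can hold, and high dilution favours ring closure over dimerisation.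

Step 31
Reactants: 39 ten-membered E-alkene
Product: 40 C8,C9 diol
Conditions: Me2BBr, CH2Cl2, −78 °C; then NaHCO3 (aq.), THF
Reagents that add atoms: none
Why: Cleavage of both methoxymethyl ethers with a bromoborane at low temperature, conditions that leave esters, the enone and the allylic chloride untouched.

Step 32
Reactants: 40 C8,C9 diol
Product: 41 C9 acetoxyacetate
Conditions: AcOCH2COCl, pyridine, DMAP (cat.), CH2Cl2, 0 °C
Reagents that add atoms: acetoxyacetyl chloride, CC(=O)OCC(Cl)=O
Why: Acylation of the secondary C9 hydroxyl; the tertiary C8 hydroxyl, flanked by three substituted carbons, should not react.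

Step 33
Reactants: 41 C9 acetoxyacetate
Product: 42 CNP0314084.4
Conditions: dimethyldioxirane, acetone–CH2Cl2, −20 → 0 °C
Reagents that add atoms: dimethyldioxirane, CC1(C)OO1
Why: Concerted epoxidation of the most nucleophilic alkene; the strained E C2=C3 bond should react before the hindered, chloride-deactivated C5=C16 and the enone, the trans-epoxide follows from the E geometry, and attack on the exposed outer face of the ring is expected to give the (2R,3R) epoxide.

## Compound list

1 | methyl pyruvate | CC(=O)C(=O)OC | starting material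
2 | methyl 2-[(triethylsilyl)oxy]prop-2-enoate | C=C(O[Si](CC)(CC)CC)C(=O)OC | intermediate
3 | methyl 2-oxo-3-[(triethylsilyl)oxy]propanoate | CC[Si](CC)(CC)OCC(=O)C(=O)OC | intermediate
4 | S-ethyl propanethioate | CCC(=O)SCC | starting material
5 | (Z)-1-(ethylsulfanyl)-1-[(trimethylsilyl)oxy]prop-1-ene | C/C=C(/O[Si](C)(C)C)SCC | intermediate
6 | methyl (2R,3R)-4-(ethylsulfanyl)-2-hydroxy-3-methyl-4-oxo-2-{[(triethylsilyl)oxy]methyl}butanoate | COC(=O)[C@](O)(CO[Si](CC)(CC)CC)[C@@H](C)C(=O)SCC | intermediate
7 | dimethyl (2R,3R)-2-hydroxy-3-methyl-2-{[(triethylsilyl)oxy]methyl}butanedioate | COC(=O)[C@](O)(CO[Si](CC)(CC)CC)[C@@H](C)C(=O)OC | intermediate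
8 | dimethyl (2R,3R)-2-(methoxymethoxy)-3-methyl-2-{[(triethylsilyl)oxy]methyl}butanedioate | COC(=O)[C@](OCOC)(CO[Si](CC)(CC)CC)[C@@H](C)C(=O)OC | intermediate
9 | methyl (2R,3R)-3-formyl-3-(methoxymethoxy)-2-methyl-4-[(triethylsilyl)oxy]butanoate (C7 aldehyde, C8 OMOM, C9 OTES, C19 ester) | O=C[C@](OCOC)(CO[Si](CC)(CC)CC)[C@@H](C)C(=O)OC | intermediate
10 | dimethyl itaconate (dimethyl 2-methylidenebutanedioate) | C=C(CC(=O)OC)C(=O)OC | starting material
11 | 2-methylidenebutane-1,4-diol | C=C(CO)CCO | intermediate
12 | 3-(chloromethyl)but-3-en-1-ol | C=C(CCl)CCO | intermediate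
13 | tert-butyl{[3-(chloromethyl)but-3-en-1-yl]oxy}diphenylsilane | C=C(CCl)CCO[Si](c1ccccc1)(c1ccccc1)C(C)(C)C | intermediate
14 | {3-chloro-2-[2-(tert-butyldiphenylsilyloxy)ethyl]prop-2-en-1-yl}bis(isopinocampheyl)borane, chlorine cis to CH2B (2E by the sequence rule), isopinocampheyl groups from (−)-α-pinene | Cl/C=C(\CB([C@H]1C[C@H]2C[C@@H]([C@@H]1C)C2(C)C)[C@H]1C[C@H]2C[C@@H]([C@@H]1C)C2(C)C)CCO[Si](c1ccccc1)(c1ccccc1)C(C)(C)C | intermediate
15 | O-bis(isopinocampheyl)boryl derivative of 16 (C7–O–B borinate, syn C6 chloride) | C=C(CCO[Si](c1ccccc1)(c1ccccc1)C(C)(C)C)[C@H](Cl)[C@@H](OB([C@H]1C[C@H]2C[C@@H]([C@@H]1C)C2(C)C)[C@H]1C[C@H]2C[C@@H]([C@@H]1C)C2(C)C)[C@](OCOC)(CO[Si](CC)(CC)CC)[C@@H](C)C(=O)OC | intermediate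
16 | methyl 5-chloro-4-hydroxy-3-(methoxymethoxy)-2-methyl-6-methylidene-8-[(tert-butyldiphenylsilyl)oxy]-3-{[(triethylsilyl)oxy]methyl}octanoate, open-chain C7 alcohol with the configuration of 17 | C=C(CCO[Si](c1ccccc1)(c1ccccc1)C(C)(C)C)[C@H](Cl)[C@@H](O)[C@](OCOC)(CO[Si](CC)(CC)CC)[C@@H](C)C(=O)OC | intermediate
17 | (3R,4R,5S)-5-{(1S)-1-chloro-2-methylidene-4-[(tert-butyldiphenylsilyl)oxy]butyl}-4-(methoxymethoxy)-3-methyl-4-{[(triethylsilyl)oxy]methyl}oxolan-2-one | C=C(CCO[Si](c1ccccc1)(c1ccccc1)C(C)(C)C)[C@H](Cl)[C@H]1OC(=O)[C@H](C)[C@@]1(OCOC)CO[Si](CC)(CC)CC | intermediate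
18 | (E)-1-(dimethylamino)-3-[(tert-butyldimethylsilyl)oxy]buta-1,3-diene | CN(C)/C=C/C(=C)O[Si](C)(C)C(C)(C)C | starting material
19 | methacrolein (2-methylprop-2-enal) | CC(=C)C=O | starting material
20 | (1R,2S)-2-(dimethylamino)-1-methyl-4-[(tert-butyldimethylsilyl)oxy]cyclohex-3-ene-1-carbaldehyde | O=C[C@]1(C)CCC(O[Si](C)(C)C(C)(C)C)=C[C@@H]1N(C)C | intermediate
21 | amino alcohol from reduction of the aldehyde of 20, configuration unchanged | OC[C@]1(C)CCC(O[Si](C)(C)C(C)(C)C)=C[C@@H]1N(C)C | intermediate
22 | (R)-4-(hydroxymethyl)-4-methylcyclohex-2-en-1-one | OC[C@@]1(C)C=CC(=O)CC1 | intermediate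
23 | (R)-4-{[(tert-butyldiphenylsilyl)oxy]methyl}-4-methylcyclohex-2-en-1-one | CC(C)(C)[Si](c1ccccc1)(c1ccccc1)OC[C@@]1(C)C=CC(=O)CC1 | intermediate
24 | (4R)-4-{[(tert-butyldiphenylsilyl)oxy]methyl}-6-hydroxy-4-methylcyclohex-2-en-1-one, both C6 epimers | CC(C)(C)[Si](c1ccccc1)(c1ccccc1)OC[C@@]1(C)C=CC(=O)C(O)C1 | intermediate
25 | (8R)-8-{[(tert-butyldiphenylsilyl)oxy]methyl}-8-methyl-1,4-dioxaspiro[4.5]dec-9-en-6-ol, both C6 epimers | CC(C)(C)[Si](c1ccccc1)(c1ccccc1)OC[C@@]1(C)C=CC2(OCCO2)C(O)C1 | intermediate
26 | (8R)-8-{[(tert-butyldiphenylsilyl)oxy]methyl}-8-methyl-1,4-dioxaspiro[4.5]dec-9-en-6-one (C11 ketone, C12 ketal) | CC(C)(C)[Si](c1ccccc1)(c1ccccc1)OC[C@@]1(C)C=CC2(OCCO2)C(=O)C1 | intermediate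
27 | {[(8S)-8-{[(tert-butyldiphenylsilyl)oxy]methyl}-8-methyl-1,4-dioxaspiro[4.5]deca-6,9-dien-6-yl]oxy}trimethylsilane | CC(C)(C)[Si](c1ccccc1)(c1ccccc1)OC[C@@]1(C)C=CC2(OCCO2)C(O[Si](C)(C)C)=C1 | intermediate
28 | (2S,3S,4R)-2-{(1S)-1-chloro-2-methylidene-4-[(tert-butyldiphenylsilyl)oxy]butyl}-3-(methoxymethoxy)-4-methyl-5-oxooxolane-3-carbaldehyde (C9 aldehyde) | C=C(CCO[Si](c1ccccc1)(c1ccccc1)C(C)(C)C)[C@H](Cl)[C@H]1OC(=O)[C@H](C)[C@@]1(OCOC)C=O | intermediate
29 | aldol adduct: lactone of 28 joined through the C9 secondary alcohol to C10 of ring A (C11 ketone, C12 dioxolane, C13=C14, C1 with CH3 and CH2OTBDPS); C1, C6–C10 and C17 as in 42 | C=C(CCO[Si](c1ccccc1)(c1ccccc1)C(C)(C)C)[C@H](Cl)[C@H]1OC(=O)[C@H](C)[C@@]1(OCOC)[C@@H](O)[C@H]2C(=O)C3(OCCO3)C=C[C@]2(C)CO[Si](c2ccccc2)(c2ccccc2)C(C)(C)C | intermediate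
30 | C9 methoxymethyl ether of 29 | C=C(CCO[Si](c1ccccc1)(c1ccccc1)C(C)(C)C)[C@H](Cl)[C@H]1OC(=O)[C@H](C)[C@@]1(OCOC)[C@@H](OCOC)[C@H]2C(=O)C3(OCCO3)C=C[C@]2(C)CO[Si](c2ccccc2)(c2ccccc2)C(C)(C)C | intermediate
31 | C11 methylidene analogue of 30 (C11=C20, C12 dioxolane) | C=C(CCO[Si](c1ccccc1)(c1ccccc1)C(C)(C)C)[C@H](Cl)[C@H]1OC(=O)[C@H](C)[C@@]1(OCOC)[C@@H](OCOC)[C@H]2C(=C)C3(OCCO3)C=C[C@]2(C)CO[Si](c2ccccc2)(c2ccccc2)C(C)(C)C | intermediate
32 | cross-conjugated dienone (C11=C20, C12 ketone, C13=C14) | C=C(CCO[Si](c1ccccc1)(c1ccccc1)C(C)(C)C)[C@H](Cl)[C@H]1OC(=O)[C@H](C)[C@@]1(OCOC)[C@@H](OCOC)[C@H]2C(=C)C(=O)C=C[C@]2(C)CO[Si](c2ccccc2)(c2ccccc2)C(C)(C)C | intermediate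
33 | C11 tertiary α-ketol (11α-OH, 11β-CH3, C12 ketone, C13=C14); C11 as in 42 | C=C(CCO[Si](c1ccccc1)(c1ccccc1)C(C)(C)C)[C@H](Cl)[C@H]1OC(=O)[C@H](C)[C@@]1(OCOC)[C@@H](OCOC)[C@H]2[C@](C)(O)C(=O)C=C[C@]2(C)CO[Si](c2ccccc2)(c2ccccc2)C(C)(C)C | intermediate
34 | C11 acetate of 33 | C=C(CCO[Si](c1ccccc1)(c1ccccc1)C(C)(C)C)[C@H](Cl)[C@H]1OC(=O)[C@H](C)[C@@]1(OCOC)[C@@H](OCOC)[C@H]2[C@](C)(OC(C)=O)C(=O)C=C[C@]2(C)CO[Si](c2ccccc2)(c2ccccc2)C(C)(C)C | intermediate
35 | diol with free C3 and C2 primary hydroxyls | C=C(CCO)[C@H](Cl)[C@H]1OC(=O)[C@H](C)[C@@]1(OCOC)[C@@H](OCOC)[C@H]2[C@](C)(OC(C)=O)C(=O)C=C[C@]2(C)CO | intermediate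
36 | C3 (1-phenyl-1H-tetrazol-5-yl) sulfide, free C2 hydroxyl | C=C(CCSc1nnnn1-c1ccccc1)[C@H](Cl)[C@H]1OC(=O)[C@H](C)[C@@]1(OCOC)[C@@H](OCOC)[C@H]2[C@](C)(OC(C)=O)C(=O)C=C[C@]2(C)CO | intermediate
37 | C3 (1-phenyl-1H-tetrazol-5-yl) sulfone, free C2 hydroxyl | C=C(CCS(=O)(=O)c1nnnn1-c1ccccc1)[C@H](Cl)[C@H]1OC(=O)[C@H](C)[C@@]1(OCOC)[C@@H](OCOC)[C@H]2[C@](C)(OC(C)=O)C(=O)C=C[C@]2(C)CO | intermediate
38 | C2 aldehyde, C3 sulfone | C=C(CCS(=O)(=O)c1nnnn1-c1ccccc1)[C@H](Cl)[C@H]1OC(=O)[C@H](C)[C@@]1(OCOC)[C@@H](OCOC)[C@H]2[C@](C)(OC(C)=O)C(=O)C=C[C@]2(C)C=O | intermediate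
39 | briarane core with (2E)-C2=C3, 8,9-bis(methoxymethoxy), 11-acetoxy, 12-oxo-13-ene, 6-chloro, 5(16)-ene; stereocentres as in 42 | C=C1C/C=C/[C@@]2(C)C=CC(=O)[C@@](C)(OC(C)=O)[C@@H]2[C@H](OCOC)[C@@]2(OCOC)[C@H](OC(=O)[C@@H]2C)[C@H]1Cl | intermediate
40 | 8,9-diol of 39 | C=C1C/C=C/[C@@]2(C)C=CC(=O)[C@@](C)(OC(C)=O)[C@@H]2[C@H](O)[C@@]2(O)[C@H](OC(=O)[C@@H]2C)[C@H]1Cl | intermediate
41 | 9-O-(acetoxyacetyl) derivative of 40 (2,3-deoxy target) | C=C1C/C=C/[C@@]2(C)C=CC(=O)[C@@](C)(OC(C)=O)[C@@H]2[C@H](OC(=O)COC(C)=O)[C@@]2(O)[C@H](OC(=O)[C@@H]2C)[C@H]1Cl | intermediate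
42 | CNP0314084.4, (1S,2R,3R,6S,7S,8R,9S,10S,11S,17R) | C=C1C[C@H]2O[C@@H]2[C@@]2(C)C=CC(=O)[C@@](C)(OC(C)=O)[C@@H]2[C@H](OC(=O)COC(C)=O)[C@@]2(O)[C@H](OC(=O)[C@@H]2C)[C@H]1Cl | target

## Step count and risk

Total: 33 steps. Longest linear sequence: 22 steps (steps 1, 2, 4–7, 11, 19–33, from methyl pyruvate). The ring A branch (steps 12–18) and the allylic chloride branch (steps 8–10) join at steps 20 and 11.

**Step 11 (key step).** Deprotonation of 13 may not be clean: competing abstraction of the C4 allylic hydrogens would lead to elimination of the silyloxy group. The 2-substituted chloroallyl unit may also equilibrate to a mixture of chlorine geometries on boron, which would erode the syn C6/C7 relation, and the α-quaternary aldehyde may react slowly with the hindered borane. The fallback forms the same C6–C7 bond by an aldol reaction. It sets out from 13 and 9. Ozonolysis of 13 (O3, then PPh3) gives 1-chloro-4-[(tert-butyldiphenylsilyl)oxy]butan-2-one F1. Its syn-selective boron-mediated aldol addition to 9 (n-Bu2BOTf, i-Pr2NEt, enolisation towards the chloromethyl group), followed by the same acid-promoted lactonisation, gives the C5 ketone chloro lactone F2. Methylenation of F2 with Cp2Ti(μ-Cl)(μ-CH2)AlMe2 returns to the route at 17.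

**Step 20 (union).** Magnesium chelation between the aldehyde and the methoxymethyl oxygen may be incomplete, so that addition through the non-chelated arrangement gives the C9 epimer; the hindered enol ether may also react slowly. The fallback changes from the open, Lewis acid-mediated pathway to a closed metal enolate pathway. It sets out from 27 and 28 and comes back at 29: 27 is converted with MeLi into its lithium enolate, which is transmetallated with Cp2ZrCl2; the zirconium enolate adds to 28 through a cyclic transition state that is syn-selective whatever the enolate geometry. No new isolated compound arises.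

**Step 30 (ring closure).** Intermolecular olefination may compete with closure of the strained ten-membered ring, and the base may also deprotonate C17 of the lactone, leading to β-elimination of the C8 methoxymethoxy group. The fallback closes the same bond by metathesis. It sets out from 37. Julia–Kocienski methylenation (KN(SiMe3)2, formaldehyde) gives the C3 terminal alkene alcohol F6. Oxidation with Dess–Martin periodinane gives the aldehyde F7, and Wittig methylenation (Ph3P=CH2, −78 °C) gives the diene F8. Ring-closing metathesis with the second-generation Hoveyda–Grubbs catalyst at high dilution returns to the route at 39.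

**Step 24 (C11 oxygenation).** Hydrogen-atom transfer may not be selective for the exocyclic enone: transfer to C5=C16 would give a radical β to the chloride and lead to loss of chlorine. The fallback separates reduction from oxidation. It sets out from 32: conjugate hydrosilylation with catalytic [(Ph3P)CuH]6 and Et3SiH gives the silyl dienol ether F5 (C11 methyl, C12 triethylsilyloxy diene); Rubottom oxidation with dimethyldioxirane on the α face and mild acidic work-up return to the route at 33.

**Step 7 (partial reduction).** The hydride may not discriminate between the two methyl esters, or may reduce the C7 ester past the aldehyde stage. The fallback sets out from 7. Hydroxyl-directed reduction of the α-hydroxy ester with BH3·SMe2 and catalytic NaBH4 gives the diol F3. Oxidation of its primary alcohol with TEMPO and PhI(OAc)2 gives the hydroxy aldehyde F4, and methoxymethylation (MOMCl, i-Pr2NEt) returns to the route at 9.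

**Step 33 (epoxidation).** The facial selectivity rests only on the ring conformation and may be poor or reversed. The fallback replaces substrate control by reagent control: it sets out from 41 and comes back at 42 by epoxidation with a fructose-derived chiral ketone and KHSO5 (buffered, 0 °C), where the catalyst enantiomer is chosen for the required face. No new compound arises.

## Further compounds

F1 | step 11 | 1-chloro-4-[(tert-butyldiphenylsilyl)oxy]butan-2-one | ClCC(=O)CCO[Si](c1ccccc1)(c1ccccc1)C(C)(C)C
F2 | step 11 | C5 ketone analogue of 17: (3R,4R,5S)-5-{(1R)-1-chloro-2-oxo-4-[(tert-butyldiphenylsilyl)oxy]butyl}-4-(methoxymethoxy)-3-methyl-4-{[(triethylsilyl)oxy]methyl}oxolan-2-one | O=C(CCO[Si](c1ccccc1)(c1ccccc1)C(C)(C)C)[C@H](Cl)[C@H]1OC(=O)[C@H](C)[C@@]1(OCOC)CO[Si](CC)(CC)CC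
F0 | step 20 | none | none
F6 | step 30 | C3 terminal alkene (but-3-enyl chain) with free C2 hydroxyl, otherwise as 37 | C=CCC(=C)[C@H](Cl)[C@H]1OC(=O)[C@H](C)[C@@]1(OCOC)[C@@H](OCOC)[C@H]2[C@](C)(OC(C)=O)C(=O)C=C[C@]2(C)CO
F7 | step 30 | C2 aldehyde of F6 | C=CCC(=C)[C@H](Cl)[C@H]1OC(=O)[C@H](C)[C@@]1(OCOC)[C@@H](OCOC)[C@H]2[C@](C)(OC(C)=O)C(=O)C=C[C@]2(C)C=O
F8 | step 30 | diene with vinyl group on C1 and terminal alkene at C3 | C=CCC(=C)[C@H](Cl)[C@H]1OC(=O)[C@H](C)[C@@]1(OCOC)[C@@H](OCOC)[C@H]2[C@](C)(OC(C)=O)C(=O)C=C[C@]2(C)C=C
F5 | step 24 | triethylsilyl dienol ether of the C11-methyl C12 ketone (C11=C12 enol ether, C13=C14) | C=C(CCO[Si](c1ccccc1)(c1ccccc1)C(C)(C)C)[C@H](Cl)[C@H]1OC(=O)[C@H](C)[C@@]1(OCOC)[C@@H](OCOC)[C@H]2C(C)=C(O[Si](CC)(CC)CC)C=C[C@]2(C)CO[Si](c2ccccc2)(c2ccccc2)C(C)(C)C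
F3 | step 7 | methyl (2R,3S)-3,4-dihydroxy-2-methyl-3-{[(triethylsilyl)oxy]methyl}butanoate | OC[C@](O)(CO[Si](CC)(CC)CC)[C@@H](C)C(=O)OC
F4 | step 7 | methyl (2R,3R)-3-formyl-3-hydroxy-2-methyl-4-[(triethylsilyl)oxy]butanoate | O=C[C@](O)(CO[Si](CC)(CC)CC)[C@@H](C)C(=O)OC
F0 | step 33 | none | none
A1 | alternative 1 | ring A-fused (2E,6Z)-cyclodecadien-8-one with C5 ketal, C9 methoxymethyl ether and C11 triethylsilyl ether | O=C1/C=C\C2(OCCO2)C/C=C/[C@@]2(C)C=CC(=O)[C@@](C)(O[Si](CC)(CC)CC)[C@@H]2[C@@H]1OCOC
A2 | alternative 2 | briarane core with ring A as the C11 tertiary α-ketol, C6 and C9 tert-butyldimethylsilyl ethers and C8 triethylsilyl ether | C=C1C[C@H]2O[C@@H]2[C@@]2(C)CCC(=O)[C@@](C)(O)[C@@H]2[C@H](O[Si](C)(C)C(C)(C)C)[C@@]2(O[Si](CC)(CC)CC)[C@H](OC(=O)[C@@H]2C)[C@@H]1O[Si](C)(C)C(C)(C)C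
A3 | alternative 3 | cis-fused chloro lactone cyclohexenone carrying C6, C7, C8 and C17 | O=C1C=C[C@@]2(O)[C@H](OC(=O)[C@@H]2C)[C@H]1Cl
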